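In this closed, stirred, isothermal vessel the single-handed catalyst G brings the reagent J onto a racemate of E and Q. Elm, the flask asked about, and the earlier ash differ in their charge of J.

all flasks: E 0.050 M; Q 0.050 M; G 0.5 mol%
- elm: J 0.60 equiv; the very flask that is asked about, followed so far
- ash: J 0.30 equiv; run made earlier
- flask: J 0.600 equiv

| run | time / h | Z / % | E / % |
|---|---|---|---|
| elm | 8.00 | 16.2 | 34.7 |
| elm | 15.0 | 19.9 | 30.5 |
| elm | 20.0 | 18.6 | 30.6 |
| elm | 30.0 | 20.3 | 28.8 |
| ash | 4.00 | 7.2 | 43.3 |
| ash | 10.0 | 10.1 | 40.1 |
| ash | 20.0 | 8.6 | 39.4 |
| ash | 30.0 | 11.2 | 38.0 |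

(scatter of a reading: 1 percentage point)

- apparent order in J when 10 % of the E and Q together are converted (percent change of the rate of making Z for one percent more J charged)
- apparent order in G when 10 % of the E and Q together are converted (percent change of the rate of making Z for one percent more G charged)

Elm looks contradictory: after 30.0 h Z stands at 20.3 % with 28.8 % of E still there, yet the J charged is worth 30.0 % of the E and Q together. Ash reads short as well, 11.2 % against 15.0 %, so I take it that unread Q uses the difference and that J is the limiting reagent. I therefore reckon with the J left, the fraction of its charge not yet turned when the stated conversion is reached, 66.7 % in elm. If the rate follows J left, the order in J at fixed conversion is the inverse of that fraction, 1.50. For the charge of ash the fraction is 33.3 %, which gives 3.00. For G, which no run varies, I guess 1.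

The forecast gives 1.9 in J (range 1.4 to 2.3) and 1.4 in G (range 1 to 2), and says: “The G order cannot be determined from these runs.”

The flask gives 1.6 in J and 1.1 in G.

    J + G + E → G + Z (k = 22600 M⁻² h⁻¹)
    J + G + Q → G + D (k = 7750 M⁻² h⁻¹)
    J ⇌ X (K = 1.05, k = 0.0640 h⁻¹)
    J + G → L (k = 1.19 M⁻¹ h⁻¹)

At 0.300 d the flask holds X at 0.00362 M, which is 12.1 % of the J charged. My 66.7 % was the charge less the J turned at the conversion asked about, and reckoned the same way from the Z and D at 0.300 d the fraction is 22.1 %. That fraction is shared by X, by the J that went into L, which stands at 8.63 % of the catalyst charged, and by J itself, which stands at 9.95 % of its own charge.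

The numbers in the tables were generated by integration for substances that don't exist; noise was put on by code.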